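The synthesis rests on cutting all three carbon–oxygen bonds of benzene ring A: O1–C8a, O–C5 and O–C7 lie ortho, ortho and para to the C4 carbonyl carried by C4a, so each can be made by pushing fluoride out of a 2,4,6-trifluorobenzoyl group. In a single flask the enolate oxygen of an open-chain 1,3-diketone first closes pyranone ring B onto C8a, and benzyloxide then replaces the fluorides at C5 and C7. The substrate is 1-(2,4,6-trifluorophenyl)tetracosane-1,3-dione, assembled in one step from 2',4',6'-trifluoroacetophenone and docosanoyl chloride; cleavage of the two benzyl ethers then gives the 5,7-dihydroxy-2-henicosylchromone.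

Key step: step 2

Remark: the target has no stereocentre, so no stereocontrol is needed; the β-diketone is drawn in its diketo form although it should exist mainly as the chelated enol.

Step 1
Reactants: 1 2',4',6'-trifluoroacetophenone [1-(2,4,6-trifluorophenyl)ethan-1-one]; 2 docosanoyl chloride
Product: 3 1-(2,4,6-trifluorophenyl)tetracosane-1,3-dione
Conditions: 1 (2 equiv), LiN(SiMe3)2 (2 equiv), THF–toluene, −78 °C; then 2 (1 equiv), −78 → 0 °C; 1 M HCl
Reagents that add atoms: none
Why: Claisen-type C-acylation of a ketone enolate by an acyl chloride: ketone 1 has a single enolizable position, so its lithium enolate can only give the desired carbon skeleton, the second equivalent of enolate deprotonates the more acidic diketone as it forms and so suppresses a second acylation, and at low temperature neither the amide base nor the enolate should attack the aryl C–F bonds.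

Step 2
Reactants: 3 1-(2,4,6-trifluorophenyl)tetracosane-1,3-dione; 4 benzyl alcohol (two equivalents are built into the product)
Product: 7 5,7-bis(benzyloxy)-2-henicosyl-4H-chromen-4-one, via 5,7-difluoro-2-henicosylchromone 5 (not isolated), via 7-benzyloxy-5-fluoro-2-henicosylchromone 6 (not isolated)
Conditions: K2CO3 (1.5 equiv), 4 Å molecular sieves, DMF, 80 °C; then NaOCH2Ph (4 equiv, pre-formed from 4 and NaH in THF, excess 4 present), 25 → 60 °C; 1 M HCl
Reagents that add atoms: benzyl alcohol, OCc1ccccc1 (the second equivalent of 4, delivered like the first as NaOCH2Ph; it supplies the second benzyloxy group)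
Why: K2CO3 turns 3 into its enolate, whose oxygen on the chain-bearing carbonyl adds to an ortho C–F carbon of the trifluorobenzoyl ring and expels fluoride through a Meisenheimer anion stabilised by the aryl ketone (O1–C8a), giving 5; benzyloxide then displaces the fluorides para (C7, via 6) and ortho (C5) to the C4 carbonyl by the same addition–elimination. The closest known reactions are the base-mediated closure of 1-(2-fluoroaryl)-1,3-diketones and 2-fluoroaroyl enamines to chromones and 4-quinolones and the alkoxide SNAr of fluoroarenes bearing an ortho or para acyl group, here simply run in sequence in one flask. Ring B closes as a six-membered ring by intramolecular O-arylation, formally a 6-endo-trig addition to the C8a=C4a–C4=O unit followed by loss of fluoride. No stereocenter is created. The step needs O- rather than C-attack of the enolate and a defined outcome among three fluorides: only the enolate oxygen reaches an ortho carbon through a six-membered transition state, the two ortho fluorines are equivalent by symmetry, and after closure C5 and C7 remain ortho and para to the carbonyl, so whichever goes first the same bis-ether results. Holding back the alkoxide until the diketone has cyclised avoids retro-Claisen cleavage, the excess of 4 reprotonates any dienolate formed at C1' of the chain, and the acidic quench reverses any alkoxide adduct at C2.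

Step 3
Reactants: 7 5,7-bis(benzyloxy)-2-henicosyl-4H-chromen-4-one
Product: 8 5,7-dihydroxy-2-henicosyl-4H-chromen-4-one
Conditions: BCl3 (5 equiv), pentamethylbenzene (6 equiv), CH2Cl2, −78 → 0 °C; then H2O
Reagents that add atoms: none
Why: Lewis-acid cleavage of aryl benzyl ethers: BCl3 coordinates the ether oxygens (at O5 helped by chelation to the C4 carbonyl), the benzyl cation is captured by pentamethylbenzene in a Friedel–Crafts alkylation before it can attack ring A, and the C2=C3 bond, the pyranone and the alkyl chain are inert to these conditions.

Compound list
1 | 2',4',6'-trifluoroacetophenone [1-(2,4,6-trifluorophenyl)ethan-1-one] | CC(=O)c1c(F)cc(F)cc1F | starting material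
2 | docosanoyl chloride | CCCCCCCCCCCCCCCCCCCCCC(=O)Cl | starting material
3 | 1-(2,4,6-trifluorophenyl)tetracosane-1,3-dione | CCCCCCCCCCCCCCCCCCCCCC(=O)CC(=O)c1c(F)cc(F)cc1F | intermediate
4 | benzyl alcohol | OCc1ccccc1 | starting material
5 | 5,7-difluoro-2-henicosyl-4H-chromen-4-one | CCCCCCCCCCCCCCCCCCCCCc1cc(=O)c2c(F)cc(F)cc2o1 | intermediate
6 | 7-(benzyloxy)-5-fluoro-2-henicosyl-4H-chromen-4-one | CCCCCCCCCCCCCCCCCCCCCc1cc(=O)c2c(F)cc(OCc3ccccc3)cc2o1 | intermediate
7 | 5,7-bis(benzyloxy)-2-henicosyl-4H-chromen-4-one | CCCCCCCCCCCCCCCCCCCCCc1cc(=O)c2c(OCc3ccccc3)cc(OCc3ccccc3)cc2o1 | intermediate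
8 | 5,7-dihydroxy-2-henicosyl-4H-chromen-4-one | CCCCCCCCCCCCCCCCCCCCCc1cc(=O)c2c(O)cc(O)cc2o1 | target

Total step count: 3. Longest linear sequence: 3 steps (1 → 3 → 7 → 8).

Steps most likely to fail

Step 2 (highest risk). The cascade may stall after one or two displacements for three reasons. Benzyloxide can deprotonate the chain methylene C1', which is vinylogous to the C4 carbonyl, and turn the chromone into an electron-rich dienolate. Traces of hydroxide would deliver a phenoxide that shuts down further substitution. Alkoxide may also slowly cleave DMF to dimethylamine, a competing nucleophile. In addition, alkoxide added before ring closure is complete would invite retro-Claisen cleavage, so ring closure should be confirmed before the alkoxide goes in. The fallback is the classical chromone synthesis, with the ring-A oxygens present from the start and ring B closed by dehydration instead of fluoride displacement. It sets out from acid chloride 2. Commercial 1-[2,4-bis(benzyloxy)-6-hydroxyphenyl]ethan-1-one F1 would be doubly deprotonated with LiN(SiMe3)2 (3 equiv, THF, −78 °C) and C-acylated with 2 to give 1-[2,4-bis(benzyloxy)-6-hydroxyphenyl]tetracosane-1,3-dione F2. Cyclodehydration of F2 (catalytic H2SO4, AcOH, 60 °C) should give 7, where the route is rejoined.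

Step 1. O-acylation of the enolate, a second acylation at C2 of the product, dehydrochlorination of 2 to a ketene, or attack of amide or enolate on an aryl C–F bond on warming could erode the diketone. Premature ring closure of the lithium diketonate would be harmless, since it only anticipates step 2. The fallback is aldol addition followed by oxidation, so that no acyl chloride meets the enolate. It sets out from 1 and 2. Acid chloride 2 would be reduced with LiAlH(OtBu)3 (THF, −78 °C) to docosanal F3. The lithium enolate of 1 (LiN(SiMe3)2, THF, −78 °C) would add to F3 to give racemic 3-hydroxy-1-(2,4,6-trifluorophenyl)tetracosan-1-one F4. Oxidation of F4 with 2-iodoxybenzoic acid (EtOAc, 75 °C) should return the route at 3.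

Step 3. The 7-ether lacks chelation assistance and may be cleaved incompletely. Friedel–Crafts benzylation of the electron-rich ring A at C6 or C8 may occur if cation capture lags. The long-chain substrate may also precipitate at low temperature. The fallback is reductive instead of Lewis-acidic cleavage, so no benzyl cation is formed. It sets out from 7: hydrogenolysis with H2 (1 atm) over 10% Pd/C in THF–EtOAc at 25 °C, stopped after uptake of two equivalents so that the C2=C3 bond is not saturated, should give 8 directly. No new compound is made (F0).

Further compounds
F1 | step 2 | 1-[2,4-bis(benzyloxy)-6-hydroxyphenyl]ethan-1-one | CC(=O)c1c(O)cc(OCc2ccccc2)cc1OCc1ccccc1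
F2 | step 2 | 1-[2,4-bis(benzyloxy)-6-hydroxyphenyl]tetracosane-1,3-dione | CCCCCCCCCCCCCCCCCCCCCC(=O)CC(=O)c1c(O)cc(OCc2ccccc2)cc1OCc1ccccc1
F3 | step 1 | docosanal | CCCCCCCCCCCCCCCCCCCCCC=O
F4 | step 1 | 3-hydroxy-1-(2,4,6-trifluorophenyl)tetracosan-1-one (racemic) | CCCCCCCCCCCCCCCCCCCCCC(O)CC(=O)c1c(F)cc(F)cc1F
F0 | step 3 | none | none
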